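## The problem

Cladonaphchrom A 19 joins C4 of a 2-methylchroman-5-ol to C1' of a 4',5'-dimethoxynaphthalene through one sp3–sp2 bond, and this junction is a hindered diarylmethine flanked by the C5 oxygen on the chroman side and the peri hydrogen at C8' on the naphthalene side. The two stereocentres, C2 (R) and C4 (S), stand 1,3 across the pyran ring and are trans. C2 has no neighbouring handle, but it can be set by asymmetric catalysis on a flat chromone. C4 is benzylic to a ring whose two ortho oxygens (O1 at C8a and the C5 oxygen) stabilise a C4 cation, so C2 can control C4 in a cation capture. For the same reason C4 is the centre most easily lost in strong acid. Three aryl oxygens must end differently (two naphthyl methyl ethers, one free chroman phenol), so the chroman oxygen needs a group that survives Lewis acid, Grignard reagent, oxidant and base and leaves under neutral conditions. The enabling feature is the naphthalene ring C1'–C4', which carries carbon at C1', oxygen at C4' para to it and a second oxygen at C5' peri to C4'; this maps onto a 2-alkylfuran (furan C2 becomes C1', the furan oxygen becomes the C4' oxygen) that has added a benzyne carrying an oxygen placeholder at its 3-position, the future C5'.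

## Retrosynthesis

**Phenol and methyl ethers (19 from 18 from 17).** The O–benzyl bond of 18 and the two O–methyl bonds are cut first. Benzyl is chosen for the chroman oxygen because it tolerates every later reagent and leaves by hydrogenolysis without acid, which spares the ionisable C4. Diol 17 carries both naphthalene oxygens free, so one double methylation serves and no differentiation of the two is needed. The forward steps only ask for exhaustive methylation of a hydrogen-bonded peri diol and a clean hydrogenolysis.

**Peri oxygen and naphthol (17 from 16 from 15).** The C5'–O bond of 17 is traced to a C5'–B bond in naphthol boronate 16, and 16 to the 1,4-epoxy-1,4-dihydronaphthalene 15 by acid isomerisation. The order matters: an oxygen at C5' would stabilise a cation at C4' and invite cleavage of the wrong bridge bond, while boron does not. The bridge is therefore opened first and boron is oxidised afterwards. The isomerisation must cleave the C1'–O bond (tertiary, benzylic, allylic cation) so that oxygen stays on C4'.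

**Naphthalene ring (15 from 8 and 12).** Bonds C1'–C8a' and C4'–C4a' are cut together, which returns furylchroman 8 and 3-borylbenzyne 14. The aryne is released from iodoaryl triflate 12 through aryl Grignard 13. Compared with a direct Friedel–Crafts union of the chromanyl cation with a ready-made naphthalene, this cut settles the positions of all three naphthalene substituents in one cycloaddition, and the C4–aryl bond can be made earlier with the small, reactive furan 7. A 3-alkoxybenzyne is polarised the other way and would place the oxygen at C8'; the boryl group reverses the polarity and is later turned into oxygen. The forward step must be distal-selective and must leave the boronate intact.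

**Aryne precursor (12 from 11 from 9).** The S–O bond of triflate 12 and the C–B bond of phenol 11 are cut, leading to commercial 2,6-diiodophenol 9, which already holds both ortho handles. One iodine is exchanged for magnesium on the unprotected phenolate (magnesiated phenolate 10) and trapped with a boron electrophile. The remaining iodine and the triflate form the pair that releases the aryne at −78 °C without fluoride, which a boronate would not tolerate.

**C4–furan bond (8 from 6 and 7).** The C4–C bond is cut to chromanol 6 and furan 7, two far simpler pieces. Capture of the chromanyl cation by a carbon nucleophile puts the new group on the pseudo-axial trajectory, trans to the C2 methyl. Adding a furyl-metal to ketone 5 and then reducing would put hydride on that trajectory and lead into the cis series, so the cation route is preferred. The step demands 2,4-trans selectivity and clean mono-alkylation of furan at its alpha carbon.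

**C2 stereocentre (6 from 5 from 4).** The C4–H and C2–H bonds are cut in turn. Chromanol 6 comes from chromanone 5 by hydride reduction (either C4 epimer serves), and 5 comes from flat chromone 4 by enantioselective conjugate reduction with a ligated copper hydride. This is the only step that needs an external source of chirality.

**Chromone (4 from 3 from 2 from 1).** The O1–C2 bond of 4 is opened to 1,3-diketone 3, the C–C bond of 3 is cut to mono-benzyl ether 2 (Claisen condensation with an acetate ester), and 2 comes from 2,6-dihydroxyacetophenone 1 by mono-benzylation.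

## Roads not taken

**Alternative 1:** The pyran ring is cut at C3–C4 and O1–C2. In the forward direction a chiral phosphoric acid dehydrates the diaryl carbinol 2-[(4,5-dimethoxynaphthalen-1-yl)(hydroxy)methyl]benzene-1,3-diol A2 to the ortho-quinone methide A3, which adds 2-methoxypropene A4 in an oxa-Diels–Alder reaction to give 2-methoxy-2-methyl-4-(4,5-dimethoxynaphthalen-1-yl)chroman-5-ol A1.
- Merits: A2 brings the naphthalene in ready-made, C4 is set by a catalyst, and the route would be roughly half as long as the chosen one.
- Weak points: A4 is hydrolysed and oligomerised by the acid that must generate A3. The donor-rich carbinol A2 ionises easily, so an uncatalysed racemic pathway competes. C2 must then be set by reducing the ketal of A1, and the stereoelectronically preferred axial hydride trajectory runs past the pseudo-axial naphthyl group, so the facial outcome is not secure.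
- Comparison: this road is clearly shorter. The chosen plan sets C2 first by a well-established type of reduction and lets it control C4 in the direction that kinetic and thermodynamic preferences both favour.

**Alternative 2:** The pyran ring is cut at O1–C8a and C4–C4a. In the forward direction 3-benzyloxybenzyne A7 is released by fluoride from 3-(benzyloxy)-2-(trimethylsilyl)phenyl trifluoromethanesulfonate A8. The hydroxyl of (R)-3-hydroxy-1-(4,5-dimethoxynaphthalen-1-yl)butan-1-one A6 attacks A7 at the carbon remote from the benzyloxy group, and the aryl anion then closes onto the ketone to give 5-(benzyloxy)-2-methyl-4-(4,5-dimethoxynaphthalen-1-yl)chroman-4-ol A5.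
- Merits: C2 comes from the simple open-chain alcohol A6, both arenes are prefabricated, A8 is a conventional silyl triflate, and the regiochemistry of A7 follows the normal alkoxy polarisation.
- Weak points: A6 can undergo retro-aldol cleavage under basic fluoride conditions. The peri-hindered naphthyl ketone is a poor acceptor, so the aryl anion formed from A7 may simply be protonated. A5 must then be deoxygenated at C4, and ionic reduction delivers hydride axially, which leaves the naphthyl group equatorial and cis to the methyl group, the wrong diastereomer.
- Comparison: this road reaches the full skeleton in fewer steps, but its C4 stereochemistry points away from the target. The chosen plan forms the C4–carbon bond, not the C4–hydrogen bond, on the axial trajectory.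

**Alternative 3:** The cut is at O1–C2, C2–C3 and C4–C1'. In the forward direction a chiral Brønsted acid condenses 3-hydroxy-2-vinylphenyl pivalate A10 with acetaldehyde A11, the vinyl group cyclises onto the oxocarbenium ion, and 1,8-dimethoxynaphthalene A12 traps the C4 cation to give the phenol pivalate A9, O-pivaloyl Cladonaphchrom A. Saponification of A9 would end the synthesis.
- Merits: three simple components form three bonds in one operation, and the cation capture has the same trans preference used in the chosen plan. If it worked, A9 would be reached by far the shortest route.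
- Weak points: phenols and aldehydes under acid prefer C-alkylation to O-aryl oxocarbenium formation. A11 can alkylate A12 directly, and A10 can oligomerise. Absolute control at C2 by a chiral acid in such a three-component cascade has no close analogue.
- Comparison: this road wins on step count and convergence. The chosen plan offers reaction types that are each individually known and a defined source for each stereocentre. The stepwise form of this capture (chromanol 6 plus A12) is kept as the fallback for the key step.

Key step: step 8

Assumption: (S)-DTBM-SEGPHOS is taken to deliver hydride to the face that gives the 2R chromanone; if the sense is the opposite, the (R)-ligand is used and nothing else changes.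

## Route

Step 1
Reactants: 1 2,6-dihydroxyacetophenone
Product: 2 1-[2-(benzyloxy)-6-hydroxyphenyl]ethan-1-one
Conditions: BnBr, K2CO3, acetone, reflux
Reagents that add atoms: benzyl bromide, BrCc1ccccc1
Why: Williamson ether synthesis; after the first alkylation the remaining hydroxyl is hydrogen-bonded to the ketone and much less reactive, so mono-benzylation is expected.

Step 2
Reactants: 2 1-[2-(benzyloxy)-6-hydroxyphenyl]ethan-1-one
Product: 4 5-(benzyloxy)-2-methyl-4H-chromen-4-one, via aryl 1,3-diketone 3 (not isolated)
Conditions: NaH, EtOAc, THF, 0 °C to reflux; then conc. HCl, MeOH, 50 °C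
Reagents that add atoms: ethyl acetate, CCOC(C)=O
Why: Claisen condensation of the ketone enolate with ethyl acetate gives the diketone, which cyclodehydrates under acid to the chromone (classical 2-methylchromone synthesis); the benzyl aryl ether is stable to warm methanolic HCl.

Step 3
Reactants: 4 5-(benzyloxy)-2-methyl-4H-chromen-4-one
Product: 5 (R)-5-(benzyloxy)-2-methylchroman-4-one
Conditions: Cu(OAc)2 (5 mol %), (S)-DTBM-SEGPHOS (5.5 mol %), (EtO)2MeSiH, tBuOH, toluene, 0 °C to rt; aq. NH4F
Reagents that add atoms: none
Why: Enantioselective conjugate reduction of a 2-alkylchromone by a bisphosphine-ligated monovalent copper hydride; the ligand selects the face of C2 that receives hydride and so sets C2 as R. Any over-reduction to the chromanol is harmless because step 4 makes it anyway.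

Step 4
Reactants: 5 (R)-5-(benzyloxy)-2-methylchroman-4-one
Product: 6 (2R,4S)-5-(benzyloxy)-2-methylchroman-4-ol
Conditions: NaBH4, MeOH–THF, 0 °C
Reagents that add atoms: none
Why: Borohydride reduction of the aryl ketone; axial hydride delivery should give mainly the 2,4-cis alcohol, but the C4 configuration is irrelevant because C4 is ionised in step 5.

Step 5
Reactants: 6 (2R,4S)-5-(benzyloxy)-2-methylchroman-4-ol; 7 furan
Product: 8 2-[(2R,4R)-5-(benzyloxy)-2-methylchroman-4-yl]furan
Conditions: furan (20 equiv), BF3·OEt2 (0.5 equiv), CH2Cl2, −78 to −30 °C
Reagents that add atoms: none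
Why: Friedel–Crafts alkylation by an SN1 path: BF3 ionises the chromanol to the 4-chromanyl cation (stabilised by O1 and the C5 benzyloxy group), which furan traps at its alpha carbon. Pseudo-axial attack through a chair-like transition state with the C2 methyl pseudo-equatorial places the furyl group trans to the methyl group, and peri strain with the C5 benzyloxy group favours the same pseudo-axial furyl isomer, so C2 controls C4.

Step 6
Reactants: 9 2,6-diiodophenol
Product: 11 2-iodo-6-(4,4,5,5-tetramethyl-1,3,2-dioxaborolan-2-yl)phenol, via magnesiated iodophenolate 10 (not isolated)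
Conditions: MeMgCl, LiCl, THF, −30 °C; iPrMgCl, −30 to 0 °C; iPrOBpin, 0 °C to rt; aq. NH4Cl
Reagents that add atoms: 2-isopropoxy-4,4,5,5-tetramethyl-1,3,2-dioxaborolane, CC(C)OB1OC(C)(C)C(C)(C)O1
Why: Iodine–magnesium exchange on an unprotected iodophenol after deprotonation, then borylation of the aryl Grignard; the electron-rich dianionic species resists a second exchange, so one iodine remains.

Step 7
Reactants: 11 2-iodo-6-(4,4,5,5-tetramethyl-1,3,2-dioxaborolan-2-yl)phenol
Product: 12 2-iodo-6-(4,4,5,5-tetramethyl-1,3,2-dioxaborolan-2-yl)phenyl trifluoromethanesulfonate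
Conditions: Tf2O, pyridine, CH2Cl2, 0 °C
Reagents that add atoms: trifluoromethanesulfonic anhydride, O=S(=O)(OS(=O)(=O)C(F)(F)F)C(F)(F)F
Why: O-sulfonylation of a phenol; the pinacol boronate and the aryl iodide are inert to Tf2O and pyridine.

Step 8
Reactants: 8 2-[(2R,4R)-5-(benzyloxy)-2-methylchroman-4-yl]furan; 12 2-iodo-6-(4,4,5,5-tetramethyl-1,3,2-dioxaborolan-2-yl)phenyl trifluoromethanesulfonate
Product: 15 2-[(1S,4S)-1-[(2R,4R)-5-(benzyloxy)-2-methylchroman-4-yl]-1,4-dihydro-1,4-epoxynaphthalen-5-yl]-4,4,5,5-tetramethyl-1,3,2-dioxaborolane (one bridgehead diastereomer named), via aryl Grignard 13 (not isolated), via 3-borylbenzyne 14 (not isolated)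
Conditions: 12 (1.5 equiv), iPrMgCl·LiCl (1.6 equiv), Et2O, −78 °C to rt
Reagents that add atoms: none
Why: Iodine–magnesium exchange on 12 is faster at −78 °C than attack on boron because the iodide is activated by the ortho triflate; on warming, aryl Grignard 13 loses MgCl(OTf) to give aryne 14. The aryne is trapped by the furan ring of 8 in a concerted but asynchronous [4+2] cycloaddition (aryne Diels–Alder reaction); the closest known reaction type is the distal-selective cycloaddition of 3-borylbenzynes with 2-substituted furans. The new six-membered carbocycle (C1', C2', C3', C4', C4a', C8a') closes by this cycloaddition, with bonds C1'–C8a' and C4'–C4a' formed suprafacially on both partners and the furan oxygen left as the 1,4-bridge. The electropositive boryl group distorts the aryne so that the carbon next to it is the more electrophilic one; it bonds first to the unsubstituted, more nucleophilic furan carbon, and the chromanyl-bearing carbon bonds to the remote aryne carbon. Sterics point the same way, since the bulky secondary chromanyl group avoids the pinacol boronate; this distal regioselectivity is the one selectivity the step needs, because it puts boron at C5', peri to the bridgehead CH at C4'. The two bridgehead stereocentres form with their relative configuration fixed by the bicyclic geometry; their sense relative to the chroman is not controlled and does not matter, as both vanish in step 9. The benzyl ether, the chroman ether and the two existing stereocentres offer no acidic or electrophilic site to the Grignard reagent at this temperature.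

Step 9
Reactants: 15 2-[(1S,4S)-1-[(2R,4R)-5-(benzyloxy)-2-methylchroman-4-yl]-1,4-dihydro-1,4-epoxynaphthalen-5-yl]-4,4,5,5-tetramethyl-1,3,2-dioxaborolane (both bridgehead diastereomers)
Product: 16 4-[(2R,4S)-5-(benzyloxy)-2-methylchroman-4-yl]-8-(4,4,5,5-tetramethyl-1,3,2-dioxaborolan-2-yl)naphthalen-1-ol
Conditions: CF3CO2H (3 equiv), CH2Cl2, −20 to 0 °C
Reagents that add atoms: none
Why: Acid-catalysed isomerisation of a 1-substituted 1,4-epoxy-1,4-dihydronaphthalene: cleavage of the C1'–O bond gives the tertiary, benzylic and allylic cation, a 1,2-hydride shift from C4' to C3' gives the protonated 4-substituted naphthalen-1(2H)-one, and tautomerisation gives the naphthol with oxygen on C4' para to the chromanyl group. Boron at C5' does not stabilise a C4' cation, so the correct bridge bond breaks; the peri hydroxyl may chelate or partly esterify the boronate, which does not affect step 10.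

Step 10
Reactants: 16 4-[(2R,4S)-5-(benzyloxy)-2-methylchroman-4-yl]-8-(4,4,5,5-tetramethyl-1,3,2-dioxaborolan-2-yl)naphthalen-1-ol
Product: 17 4-[(2R,4S)-5-(benzyloxy)-2-methylchroman-4-yl]naphthalene-1,8-diol
Conditions: NaBO3·4H2O, THF–H2O, rt, argon; aq. Na2S2O3
Reagents that add atoms: sodium perborate (tetrahydrate), [Na+].[Na+].O[B-]1(O)OO[B-](O)(O)OO1
Why: Oxidation of an aryl boronate by perborate (aryl migration from boron to oxygen) replaces boron by hydroxyl at the same carbon; the mild, weakly basic medium spares the benzyl ether and limits oxidation of the electron-rich diol, which is carried on without storage.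

Step 11
Reactants: 17 4-[(2R,4S)-5-(benzyloxy)-2-methylchroman-4-yl]naphthalene-1,8-diol
Product: 18 (2R,4S)-5-(benzyloxy)-4-(4,5-dimethoxynaphthalen-1-yl)-2-methylchroman
Conditions: MeI (excess), K2CO3, DMF, 40 °C, argon
Reagents that add atoms: iodomethane, CI
Why: Double Williamson O-methylation; the second hydroxyl is hydrogen-bonded to the first methoxy group and reacts more slowly, hence excess MeI in warm DMF, the usual conditions for peri-dimethoxynaphthalenes.

Step 12
Reactants: 18 (2R,4S)-5-(benzyloxy)-4-(4,5-dimethoxynaphthalen-1-yl)-2-methylchroman
Product: 19 Cladonaphchrom A, (2R,4S)-4-(4,5-dimethoxynaphthalen-1-yl)-2-methylchroman-5-ol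
Conditions: H2 (1 atm), Pd/C (10 wt %), EtOAc–MeOH, rt
Reagents that add atoms: none
Why: Hydrogenolysis of the benzyl aryl ether under neutral conditions; the naphthalene, the methyl ethers and the C4–aryl bond are not touched at one atmosphere, and neither stereocentre is exposed to acid or base.

## Compound list

1 | 2,6-dihydroxyacetophenone | CC(=O)c1c(O)cccc1O | starting material
2 | 1-[2-(benzyloxy)-6-hydroxyphenyl]ethan-1-one | CC(=O)c1c(O)cccc1OCc1ccccc1 | intermediate
3 | 1-[2-(benzyloxy)-6-hydroxyphenyl]butane-1,3-dione | CC(=O)CC(=O)c1c(O)cccc1OCc1ccccc1 | intermediate (not isolated)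
4 | 5-(benzyloxy)-2-methyl-4H-chromen-4-one | Cc1cc(=O)c2c(OCc3ccccc3)cccc2o1 | intermediate
5 | (R)-5-(benzyloxy)-2-methylchroman-4-one | C[C@@H]1CC(=O)c2c(OCc3ccccc3)cccc2O1 | intermediate
6 | (2R,4S)-5-(benzyloxy)-2-methylchroman-4-ol (2,4-cis; the C4 epimer serves equally) | O[C@H]1C[C@@H](C)Oc2cccc(OCc3ccccc3)c21 | intermediate
7 | furan | c1ccoc1 | starting material
8 | 2-[(2R,4R)-5-(benzyloxy)-2-methylchroman-4-yl]furan (2,4-trans) | o1cccc1[C@@H]3C[C@@H](C)Oc4cccc(OCc5ccccc5)c43 | intermediate
9 | 2,6-diiodophenol | Oc1c(I)cccc1I | starting material
10 | chloromagnesium 2-(chloromagnesio)-6-iodophenolate | Cl[Mg]Oc1c(I)cccc1[Mg]Cl | intermediate (not isolated)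
11 | 2-iodo-6-(4,4,5,5-tetramethyl-1,3,2-dioxaborolan-2-yl)phenol | Oc1c(I)cccc1B1OC(C)(C)C(C)(C)O1 | intermediate
12 | 2-iodo-6-(4,4,5,5-tetramethyl-1,3,2-dioxaborolan-2-yl)phenyl trifluoromethanesulfonate | CC1(C)OB(OC1(C)C)c1cccc(I)c1OS(=O)(=O)C(F)(F)F | intermediate
13 | 2-(chloromagnesio)-6-(4,4,5,5-tetramethyl-1,3,2-dioxaborolan-2-yl)phenyl trifluoromethanesulfonate | CC1(C)OB(OC1(C)C)c1cccc([Mg]Cl)c1OS(=O)(=O)C(F)(F)F | intermediate (not isolated)
14 | 3-(4,4,5,5-tetramethyl-1,3,2-dioxaborolan-2-yl)benzyne | CC1(C)OB(OC1(C)C)C1=CC=CC#C1 | intermediate (not isolated)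
15 | 2-[(1S,4S)-1-[(2R,4R)-5-(benzyloxy)-2-methylchroman-4-yl]-1,4-dihydro-1,4-epoxynaphthalen-5-yl]-4,4,5,5-tetramethyl-1,3,2-dioxaborolane (drawn; the 1R,4R bridgehead diastereomer also forms and serves) | CC1(C)OB(OC1(C)C)c5cccc6c5[C@@H]7C=C[C@]6(O7)[C@@H]3C[C@@H](C)Oc4cccc(OCc8ccccc8)c43 | intermediate
16 | 4-[(2R,4S)-5-(benzyloxy)-2-methylchroman-4-yl]-8-(4,4,5,5-tetramethyl-1,3,2-dioxaborolan-2-yl)naphthalen-1-ol | Oc1ccc([C@@H]2C[C@@H](C)Oc3cccc(OCc4ccccc4)c32)c2cccc(B3OC(C)(C)C(C)(C)O3)c12 | intermediate
17 | 4-[(2R,4S)-5-(benzyloxy)-2-methylchroman-4-yl]naphthalene-1,8-diol | Oc1ccc([C@@H]2C[C@@H](C)Oc3cccc(OCc4ccccc4)c32)c2cccc(O)c12 | intermediate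
18 | (2R,4S)-5-(benzyloxy)-4-(4,5-dimethoxynaphthalen-1-yl)-2-methylchroman | COc1ccc([C@@H]2C[C@@H](C)Oc3cccc(OCc4ccccc4)c32)c2cccc(OC)c12 | intermediate
19 | Cladonaphchrom A, (2R,4S)-4-(4,5-dimethoxynaphthalen-1-yl)-2-methylchroman-5-ol | COc1cccc2c([C@@H]3C[C@@H](C)Oc4cccc(O)c43)ccc(OC)c12 | target

## Step count and risks

Total step count: 12. Longest linear sequence: 10 steps (steps 1–5 and 8–12 from 1); the aryne precursor 12 takes 2 steps (6 and 7) from 9.

**Step 8 (key step).** The most likely failures are erosion of the distal regioselectivity if steric and electronic preferences prove weaker for this furan than expected, and consumption of the aryne by self-reaction or by the organomagnesium species when the hindered furan traps it slowly. Fallback: the naphthalene is not grown on the furan. Chromanol 6 is ionised with BF3·OEt2 in CH2Cl2 in the presence of 1,8-dimethoxynaphthalene A12, which is alkylated para to a methoxy group with the same pseudo-axial, trans-selective capture as in step 5. This sets out from 6 and returns at 18. It makes no compound outside the list, so its entry below is F0. Its own weakness is competing ortho alkylation of the arene.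

**Step 5.** Furan may oligomerise under the Lewis acid faster than it traps the cation, the product may be alkylated a second time at its free alpha carbon, and facial selectivity at C4 may be incomplete. Fallback: chromanol 6 is coupled instead with 2-(trimethylsilyloxy)furan (BF3·OEt2, CH2Cl2, −78 °C), a far stronger and acid-tolerant nucleophile, in a vinylogous Mukaiyama-type alkylation. This gives 5-[(2R,4R)-5-(benzyloxy)-2-methylchroman-4-yl]furan-2(5H)-one F1. Reduction of F1 with iBu2AlH at −78 °C gives the lactol 5-[(2R,4R)-5-(benzyloxy)-2-methylchroman-4-yl]-2,5-dihydrofuran-2-ol F2, which loses water on mild acid treatment and aromatises to the furan. This sets out from 6 and returns at 8.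

**Step 9.** Protodeboronation of the electron-rich naphthyl boronate, or interference of the boronate with the new peri hydroxyl, may accompany the acid step. Fallback: the order is changed. The boronate of 15 is oxidised first (NaBO3·4H2O) to (1S,4S)-1-[(2R,4R)-5-(benzyloxy)-2-methylchroman-4-yl]-1,4-dihydro-1,4-epoxynaphthalen-5-ol F3. Acetylation (Ac2O, pyridine) gives (1S,4S)-1-[(2R,4R)-5-(benzyloxy)-2-methylchroman-4-yl]-1,4-dihydro-1,4-epoxynaphthalen-5-yl acetate F4, in which the C5' oxygen is electron-poor and does not redirect the ionisation. Isomerisation of F4 with CF3CO2H gives 5-[(2R,4S)-5-(benzyloxy)-2-methylchroman-4-yl]-8-hydroxynaphthalen-1-yl acetate F5, and methanolysis of F5 (K2CO3, MeOH) gives the diol. This sets out from 15 and returns at 17. If the fault lies in the bridgehead cation itself (hydride migration from chroman C4), the fallback given for step 8 applies.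

**Step 3.** Enantioselection at C2 may be incomplete for a chromone carrying a C5 alkoxy group. Fallback: chromone 4 is reduced without asymmetric induction (Cu(OAc)2, an achiral bisphosphine, (EtO)2MeSiH) to racemic 5-(benzyloxy)-2-methylchroman-4-one F6. F6 is then resolved kinetically by asymmetric transfer hydrogenation with the enantiomer of RuCl(p-cymene)(TsDPEN) matched to the 2R ketone (HCO2H, Et3N), which reduces that enantiomer to the cis alcohol and leaves the 2S half of F6 untouched. This sets out from 4 and returns at 6, at the cost of at most half the material.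

**Step 6.** Exchange on the dianionic phenolate may be sluggish or may go on to the second iodine, and the aryl Grignard may be protonated before it is borylated. Fallback: the phenol is protected first. 9 is converted with MOMCl and iPr2NEt to 1,3-diiodo-2-(methoxymethoxy)benzene F7. One iodine of F7 is exchanged with iPrMgCl·LiCl at −40 °C and trapped with iPrOBpin to give 2-[3-iodo-2-(methoxymethoxy)phenyl]-4,4,5,5-tetramethyl-1,3,2-dioxaborolane F8. The acetal of F8 is then removed with HCl in MeOH. This sets out from 9 and returns at 11.

## Further compounds

F0 | step 8 | none | none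
F1 | step 5 | 5-[(2R,4R)-5-(benzyloxy)-2-methylchroman-4-yl]furan-2(5H)-one (both epimers at the lactone carbon) | O=C1C=CC(O1)[C@@H]2C[C@@H](C)Oc3cccc(OCc4ccccc4)c32
F2 | step 5 | 5-[(2R,4R)-5-(benzyloxy)-2-methylchroman-4-yl]-2,5-dihydrofuran-2-ol (mixture of epimers at both ring carbons bearing oxygen) | OC1C=CC(O1)[C@@H]2C[C@@H](C)Oc3cccc(OCc4ccccc4)c32
F3 | step 9 | (1S,4S)-1-[(2R,4R)-5-(benzyloxy)-2-methylchroman-4-yl]-1,4-dihydro-1,4-epoxynaphthalen-5-ol (and its 1R,4R bridgehead diastereomer) | Oc5cccc6c5[C@@H]7C=C[C@]6(O7)[C@@H]3C[C@@H](C)Oc4cccc(OCc8ccccc8)c43
F4 | step 9 | (1S,4S)-1-[(2R,4R)-5-(benzyloxy)-2-methylchroman-4-yl]-1,4-dihydro-1,4-epoxynaphthalen-5-yl acetate (and its 1R,4R bridgehead diastereomer) | CC(=O)Oc5cccc6c5[C@@H]7C=C[C@]6(O7)[C@@H]3C[C@@H](C)Oc4cccc(OCc8ccccc8)c43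
F5 | step 9 | 5-[(2R,4S)-5-(benzyloxy)-2-methylchroman-4-yl]-8-hydroxynaphthalen-1-yl acetate | CC(=O)Oc1cccc2c([C@@H]3C[C@@H](C)Oc4cccc(OCc5ccccc5)c43)ccc(O)c12
F6 | step 3 | racemic 5-(benzyloxy)-2-methylchroman-4-one | CC1CC(=O)c2c(OCc3ccccc3)cccc2O1
F7 | step 6 | 1,3-diiodo-2-(methoxymethoxy)benzene | COCOc1c(I)cccc1I
F8 | step 6 | 2-[3-iodo-2-(methoxymethoxy)phenyl]-4,4,5,5-tetramethyl-1,3,2-dioxaborolane | COCOc1c(I)cccc1B1OC(C)(C)C(C)(C)O1
A1 | alternative 1 | 2-methoxy-2-methyl-4-(4,5-dimethoxynaphthalen-1-yl)chroman-5-ol | COc1cccc2c([C@@H]3C[C@](C)(OC)Oc4cccc(O)c43)ccc(OC)c12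
A2 | alternative 1 | 2-[(4,5-dimethoxynaphthalen-1-yl)(hydroxy)methyl]benzene-1,3-diol | OC(c1c(O)cccc1O)c1ccc(OC)c2c(OC)cccc12
A3 | alternative 1 | 6-[(4,5-dimethoxynaphthalen-1-yl)methylidene]-5-hydroxycyclohexa-2,4-dien-1-one | O=C1C=CC=C(O)C1=Cc1ccc(OC)c2c(OC)cccc12
A4 | alternative 1 | 2-methoxypropene | COC(C)=C
A5 | alternative 2 | 5-(benzyloxy)-2-methyl-4-(4,5-dimethoxynaphthalen-1-yl)chroman-4-ol | COc1cccc2c([C@]3(O)C[C@@H](C)Oc4cccc(OCc5ccccc5)c43)ccc(OC)c12
A6 | alternative 2 | (R)-3-hydroxy-1-(4,5-dimethoxynaphthalen-1-yl)butan-1-one | C[C@@H](O)CC(=O)c1ccc(OC)c2c(OC)cccc12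
A7 | alternative 2 | 3-(benzyloxy)benzyne | C1(OCc2ccccc2)=CC=CC#C1
A8 | alternative 2 | 3-(benzyloxy)-2-(trimethylsilyl)phenyl trifluoromethanesulfonate | C[Si](C)(C)c1c(OCc2ccccc2)cccc1OS(=O)(=O)C(F)(F)F
A9 | alternative 3 | O-pivaloyl Cladonaphchrom A | COc1cccc2c([C@@H]3C[C@@H](C)Oc4cccc(OC(=O)C(C)(C)C)c43)ccc(OC)c12
A10 | alternative 3 | 3-hydroxy-2-vinylphenyl pivalate | C=Cc1c(O)cccc1OC(=O)C(C)(C)C
A11 | alternative 3 | acetaldehyde | CC=O
A12 | alternative 3 | 1,8-dimethoxynaphthalene | COc1cccc2cccc(OC)c12
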